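**Retrosynthetic overview**
1. Feature: in the 14-membered carbocycle C1–C14, only C10 and C11 lie between the Z C8=C9(Me) alkene and the C12–C13 oxirane. C10–C11–C12 can therefore be carried as a 1-substituted cyclopropanol, and C9 as a Z alkenyl iodide.
2. Key disconnection C9–C10: a palladium homoenolate cross-coupling opens the cyclopropanol, closes the macrocycle and leaves a C12 ketone next to quaternary C13.
3. Oxirane: C12 ketone, then (12R)-alcohol, then mesylate, then displacement by the C13 oxygen with inversion (12S). The permanent rings form in the order 14-membered ring (step 12), oxirane (step 15). A γ-lactone (step 9) and the cyclopropane (step 10) are temporary.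
4. Open chain: (R)-α-terpineol gives C3–C8 and C15 and sets C6. An iodo-Wittig reaction adds C9, HWE and MeMgBr add C1, C2 and C14, and methyl pyruvate adds C12 and C13 by a bis(oxazoline)–Cu(OTf)2 Mukaiyama aldol. CBS reduction sets C1, and EtMgBr adds C10 and C11 by a Kulinkovich reaction.
5. Protecting groups: TES on the tertiary C13 and C15 oxygens and TBDPS on C1, so that acid methanolysis frees C13–OH alone for oxirane closure. Both acetates go on last, after all palladium chemistry.

Key step: step 12

Numbering used throughout: C1 (CHOAc), C2=C3(Me), C4, C5, C6 (bearing C15 = CMe2O), C7, C8=C9(Me), C10, C11, C12–C13(Me) oxirane, C14. The target is 1S, 6R, 12S, 13R, 2E, 8Z, with C11 and C14 cis on the oxirane.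

Assumption: (R)-(+)-α-terpineol and (R,R)-t-Bu-box are bought enantiopure. The (R,R)-ligand is chosen because the (S,S)-ligand is known to give (S)-carbinols from pyruvate esters.

Step 1
Reactants: 1 (R)-α-terpineol
Product: 2 (R)-α-terpinyl triethylsilyl ether
Conditions: TESOTf, 2,6-lutidine, CH2Cl2, 0 °C
Reagents that add atoms: triethylsilyl trifluoromethanesulfonate, CC[Si](CC)(CC)OS(=O)(=O)C(F)(F)F
Why: Silyl triflate silylation of a tertiary alcohol, which masks C15–OH so that it cannot form a lactol with C8 or a hemiketal with C3 once the ring is cleaved, and which leaves C6 untouched.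

Step 2
Reactants: 2 (R)-α-terpinyl triethylsilyl ether
Product: 4 (3R)-6-oxo-3-[2-(triethylsilyloxy)propan-2-yl]heptanal, via secondary ozonide 3 (not isolated)
Conditions: O3, CH2Cl2, −78 °C; then PPh3, −78 °C to rt
Reagents that add atoms: ozone, [O-][O+]=O
Why: Ozonolysis with reductive work-up cleaves the only alkene into the C3 methyl ketone and the C8 aldehyde, and C6 is not alpha to either carbonyl and so cannot epimerise.

Step 3
Reactants: 4 (3R)-6-oxo-3-[2-(triethylsilyloxy)propan-2-yl]heptanal
Product: 5 (5R,7Z)-8-iodo-5-[2-(triethylsilyloxy)propan-2-yl]non-7-en-2-one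
Conditions: EtPPh3I, n-BuLi, THF, rt; I2, −78 °C; NaN(SiMe3)2, −20 °C; then 4, −78 °C
Reagents that add atoms: ethyltriphenylphosphonium iodide, CC[P+](c1ccccc1)(c1ccccc1)c1ccccc1.[I-]; iodine, II
Why: Stork–Zhao-type Wittig olefination, in which the non-stabilised ylide Ph3P=C(I)CH3 reacts under kinetic control to place C7 and iodine cis (8Z) and at −78 °C takes the aldehyde far faster than the methyl ketone.

Step 4
Reactants: 5 (5R,7Z)-8-iodo-5-[2-(triethylsilyloxy)propan-2-yl]non-7-en-2-one
Product: 6 (2E,6R,8Z)-9-iodo-N-methoxy-N,3-dimethyl-6-[2-(triethylsilyloxy)propan-2-yl]deca-2,8-dienamide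
Conditions: (EtO)2P(O)CH2C(O)N(OMe)Me, NaH, THF, 0 °C to 50 °C; minor 2Z isomer removed by chromatography
Reagents that add atoms: diethyl (N-methoxy-N-methylcarbamoylmethyl)phosphonate, CCOP(=O)(CC(=O)N(C)OC)OCC
Why: Horner–Wadsworth–Emmons olefination of a methyl ketone with a stabilised phosphonate anion should favour the 2E isomer, with the amide trans to the C4 chain, and the alkenyl iodide and silyl ether tolerate NaH.

Step 5
Reactants: 6 (2E,6R,8Z)-9-iodo-N-methoxy-N,3-dimethyl-6-[2-(triethylsilyloxy)propan-2-yl]deca-2,8-dienamide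
Product: 7 (3E,7R,9Z)-10-iodo-4-methyl-7-[2-(triethylsilyloxy)propan-2-yl]undeca-3,9-dien-2-one
Conditions: MeMgBr, THF, −20 °C to 0 °C
Reagents that add atoms: methylmagnesium bromide, C[Mg]Br
Why: Weinreb ketone synthesis, in which the chelated tetrahedral adduct prevents over-addition, the β,β-disubstituted alkene disfavours 1,4-addition, and MeMgBr does not exchange with an alkenyl iodide; the new methyl group is C14.

Step 6
Reactants: 7 (3E,7R,9Z)-10-iodo-4-methyl-7-[2-(triethylsilyloxy)propan-2-yl]undeca-3,9-dien-2-one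
Product: 8 2-(trimethylsilyloxy)-1,3-diene of 7 (C14H2=C1(OTMS)–C2H=C3)
Conditions: LiN(SiMe3)2, TMSCl, THF, −78 °C
Reagents that add atoms: chlorotrimethylsilane, C[Si](C)(C)Cl
Why: Kinetic enolisation with O-silylation, in which the amide base removes the alpha-prime C14 proton to give the cross-conjugated enolate and is too mild at −78 °C to dehydroiodinate C8=C9.

Step 7
Reactants: 8 2-(trimethylsilyloxy)-1,3-diene of 7; 9 methyl pyruvate
Product: 11 methyl (2R,5E,9R,11Z)-2-hydroxy-12-iodo-2,6-dimethyl-4-oxo-9-[2-(triethylsilyloxy)propan-2-yl]trideca-5,11-dienoate, via aldol trimethylsilyl ether 10 (not isolated)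
Conditions: Cu(OTf)2 (10 mol %), (R,R)-t-Bu-box [2,2'-isopropylidenebis((4R)-4-tert-butyl-2-oxazoline)] (11 mol %), THF, −78 °C; then citric acid, MeOH, 0 °C
Reagents that add atoms: none
Why: Catalytic enantioselective Mukaiyama aldol addition, in which pyruvate chelates the square-planar divalent copper centre through both carbonyls, a tert-butyl group of the ligand shields one ketone face, and C14 attacks the open face to set (13R); the fully substituted C3 terminus disfavours the hetero-Diels–Alder path, and citric acid removes only the trimethylsilyl group.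

Step 8
Reactants: 11 methyl (2R,5E,9R,11Z)-2-hydroxy-12-iodo-2,6-dimethyl-4-oxo-9-[2-(triethylsilyloxy)propan-2-yl]trideca-5,11-dienoate
Product: 12 C13,C15-bis(triethylsilyl) ether of 11
Conditions: TESOTf, 2,6-lutidine, CH2Cl2, −78 °C to 0 °C
Reagents that add atoms: triethylsilyl trifluoromethanesulfonate, CC[Si](CC)(CC)OS(=O)(=O)C(F)(F)F
Why: Silyl triflate silylation covers the hindered tertiary C13 carbinol without the strong base that would trigger retro-aldol cleavage, and the excess reagent would re-silylate any C15 hydroxyl bared in step 7.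

Step 9
Reactants: 12 C13,C15-bis(triethylsilyl) ether of 11
Product: 14 (3R,5S)-3-methyl-3-(triethylsilyloxy)-5-alkenyl-γ-butyrolactone (C12 carbonyl; ring O on C1), via γ-hydroxy ester 13 (not isolated)
Conditions: (R)-Me-CBS [(R)-1-methyl-3,3-diphenyltetrahydropyrrolo[1,2-c][1,3,2]oxazaborole] (0.5 equiv), catecholborane, toluene, −78 °C; MeOH quench; then pyridinium p-toluenesulfonate (10 mol %), toluene, 40 °C
Reagents that add atoms: none
Why: Corey–Bakshi–Shibata reduction, in which the alkenyl arm acts as the large group so that the (R)-catalyst gives (1S), followed by deliberate acid-catalysed lactonisation of a γ-hydroxy ester that would cyclise anyway; the lactone lets a C1 epimer be removed by chromatography and is a less crowded carbonyl for step 10.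

Step 10
Reactants: 14 (3R,5S)-3-methyl-3-(triethylsilyloxy)-5-alkenyl-γ-butyrolactone
Product: 15 cyclopropanol diol (C10–C12 cyclopropanol and free C1–OH)
Conditions: EtMgBr (4 equiv, slow addition), Ti(OiPr)4 (1 equiv), THF, 0 °C to rt
Reagents that add atoms: ethylmagnesium bromide, CC[Mg]Br
Why: Kulinkovich reaction on a lactone, in which the titanacyclopropane from EtMgBr and Ti(OiPr)4 acts as a 1,2-dicarbanion on C12, adds C10 and C11 and releases C1–O as the alcohol; trisubstituted alkenes do not undergo ligand exchange, and an unactivated alkenyl iodide exchanges only slowly with EtMgBr at this temperature.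

Step 11
Reactants: 15 cyclopropanol diol
Product: 16 open-chain precursor (C10–C12 cyclopropanol; C13–OTES; C1–OTBDPS; C15–OTES; Z C9 iodide)
Conditions: TBDPSCl, imidazole, DMF, 0 °C to rt
Reagents that add atoms: tert-butylchlorodiphenylsilane, CC(C)(C)[Si](Cl)(c1ccccc1)c1ccccc1
Why: Chemoselective silylation (silyl chloride and imidazole), in which the bulky chloride takes the secondary allylic C1–OH and leaves the tertiary cyclopropanol buried next to quaternary C13; TBDPS is chosen because it outlasts the acid methanolysis of step 15.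

Step 12
Reactants: 16 open-chain precursor
Product: 17 14-membered C12 ketone (1S,6R,13R,2E,8Z) with C1–OTBDPS and C13,C15–OTES
Conditions: Pd(OAc)2 (10 mol %), XPhos [2-dicyclohexylphosphino-2',4',6'-triisopropylbiphenyl] (20 mol %), Cs2CO3 (3 equiv), toluene, 80 °C, 16 added by syringe pump to a final 1 mM
Reagents that add atoms: none
Why: Zerovalent palladium formed from Pd(OAc)2 and XPhos inserts into the C9–I bond, carbonate-assisted exchange of iodide for the C12 cyclopropoxide and strain-driven β-carbon elimination give a C10 alkylpalladium homoenolate, and C(sp2)–C(sp3) reductive elimination forms C9–C10 and reveals the C12 ketone. The closest known reaction type is the palladium-catalysed ring-opening cross-coupling of tertiary cyclopropanols with aryl and alkenyl halides, including intramolecular closures of seven-membered rings, so only the ring size is extended. The 14-membered carbocycle is closed end to end by reductive elimination from a 15-membered palladacycle, with slow addition and high dilution to hold back dimerisation. No stereocentre is formed: C1, C6 and C13 are spectators, and quaternary C13 cannot epimerise beside the new ketone. The Z geometry at C9 is kept because oxidative addition and reductive elimination are both stereoretentive, and ring cleavage raises no regiochemical question because breaking either C12–CH2 bond gives the same homoenolate. The remaining demand, reductive elimination faster than β-hydride elimination to the vinyl ketone, is addressed by the bulky electron-rich biaryl phosphine, while the silyl ethers at C1 and C13 block alcohol oxidation and α-ketol rearrangement.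

Step 13
Reactants: 17 14-membered C12 ketone
Product: 18 (12R)-alcohol of the macrocycle (12,13-syn)
Conditions: LiBH(s-Bu)3, THF, −78 °C; AcOH quench at −78 °C; then pH 7 buffer, H2O2, 0 °C
Reagents that add atoms: none
Why: Felkin–Anh controlled hydride reduction, in which the bulky borohydride approaches anti to the C13–OTES bond and past the small C13 methyl group to give the 12,13-syn (12R) alcohol, and the cold acidic quench prevents migration of the C13 silyl group to the new alkoxide.

Step 14
Reactants: 18 (12R)-alcohol of the macrocycle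
Product: 19 (12R)-mesylate
Conditions: MsCl, Et3N, CH2Cl2, 0 °C
Reagents that add atoms: methanesulfonyl chloride, CS(=O)(=O)Cl
Why: Mesylation through sulfene, a small electrophile that reaches the hindered C12 hydroxyl, proceeds with retention because the C12–O bond is not broken.

Step 15
Reactants: 19 (12R)-mesylate
Product: 21 (12S,13R)-epoxide with free C15–OH and C1–OTBDPS, via dihydroxy mesylate 20 (not isolated)
Conditions: camphor-10-sulfonic acid (20 mol %), MeOH–CH2Cl2, 0 °C to rt; then K2CO3 (excess), rt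
Reagents that add atoms: none
Why: Acid-catalysed methanolysis removes both triethylsilyl ethers far faster than the acid-stable TBDPS ether, and on adding K2CO3 the C13 alkoxide displaces the C12 mesylate in an intramolecular Williamson (3-exo-tet SN2) closure with inversion, 12R to 12S with C13 unchanged, while the masked C1 oxygen cannot compete by closing a tetrahydrofuran.

Step 16
Reactants: 21 (12S,13R)-epoxide with free C15–OH and C1–OTBDPS
Product: 22 epoxy diol (C1–OH and C15–OH free)
Conditions: Bu4NF, THF, 0 °C to rt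
Reagents that add atoms: none
Why: Fluoride-induced desilylation driven by the Si–F bond frees C1–OH, and opening of the oxirane by that oxygen would need a disfavoured 5-endo or 4-exo attack.

Step 17
Reactants: 22 epoxy diol
Product: 23 target CNP0282098.1 (1S,6R,12S,13R,2E,8Z diacetate)
Conditions: Ac2O (excess), Et3N, 4-(dimethylamino)pyridine, CH2Cl2, rt to 40 °C
Reagents that add atoms: acetic anhydride, CC(=O)OC(C)=O
Why: 4-(Dimethylamino)pyridine-catalysed acylation through the N-acetylpyridinium ion acetylates the secondary allylic C1–OH and, on longer exposure, the tertiary C15–OH, under basic conditions that leave the oxirane and all stereocentres untouched.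

**Compound list**
1 | (R)-α-terpineol | CC1=CC[C@@H](CC1)C(C)(C)O | starting material
2 | (R)-α-terpinyl triethylsilyl ether | CC1=CC[C@@H](CC1)C(C)(C)O[Si](CC)(CC)CC | intermediate
3 | secondary ozonide of 2 (1,2,4-trioxolane bridging C3 and C8) | CC12CC[C@@H](C(C)(C)O[Si](CC)(CC)CC)CC(OO1)O2 | intermediate
4 | (3R)-6-oxo-3-[2-(triethylsilyloxy)propan-2-yl]heptanal | CC(=O)CC[C@@H](C(C)(C)O[Si](CC)(CC)CC)CC=O | intermediate
5 | (5R,7Z)-8-iodo-5-[2-(triethylsilyloxy)propan-2-yl]non-7-en-2-one | CC(=O)CC[C@@H](C(C)(C)O[Si](CC)(CC)CC)C/C=C(/C)I | intermediate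
6 | (2E,6R,8Z)-9-iodo-N-methoxy-N,3-dimethyl-6-[2-(triethylsilyloxy)propan-2-yl]deca-2,8-dienamide | CON(C)C(=O)/C=C(\C)CC[C@@H](C(C)(C)O[Si](CC)(CC)CC)C/C=C(/C)I | intermediate
7 | (3E,7R,9Z)-10-iodo-4-methyl-7-[2-(triethylsilyloxy)propan-2-yl]undeca-3,9-dien-2-one | CC(=O)/C=C(\C)CC[C@@H](C(C)(C)O[Si](CC)(CC)CC)C/C=C(/C)I | intermediate
8 | 2-(trimethylsilyloxy)-1,3-diene of 7 | C=C(O[Si](C)(C)C)/C=C(\C)CC[C@@H](C(C)(C)O[Si](CC)(CC)CC)C/C=C(/C)I | intermediate
9 | methyl pyruvate | COC(=O)C(C)=O | starting material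
10 | aldol adduct as C13 trimethylsilyl ether (13R) | COC(=O)[C@](C)(O[Si](C)(C)C)CC(=O)/C=C(\C)CC[C@@H](C(C)(C)O[Si](CC)(CC)CC)C/C=C(/C)I | intermediate
11 | methyl (2R,5E,9R,11Z)-2-hydroxy-12-iodo-2,6-dimethyl-4-oxo-9-[2-(triethylsilyloxy)propan-2-yl]trideca-5,11-dienoate | COC(=O)[C@](C)(O)CC(=O)/C=C(\C)CC[C@@H](C(C)(C)O[Si](CC)(CC)CC)C/C=C(/C)I | intermediate
12 | C13,C15-bis(triethylsilyl) ether of 11 | COC(=O)[C@](C)(O[Si](CC)(CC)CC)CC(=O)/C=C(\C)CC[C@@H](C(C)(C)O[Si](CC)(CC)CC)C/C=C(/C)I | intermediate
13 | (1S,13R)-γ-hydroxy ester | COC(=O)[C@](C)(O[Si](CC)(CC)CC)C[C@H](O)/C=C(\C)CC[C@@H](C(C)(C)O[Si](CC)(CC)CC)C/C=C(/C)I | intermediate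
14 | (3R,5S)-γ-butyrolactone (C12 carbonyl, ring O on C1; 1S,13R) | O=C1O[C@@H](C[C@@]1(C)O[Si](CC)(CC)CC)/C=C(\C)CC[C@@H](C(C)(C)O[Si](CC)(CC)CC)C/C=C(/C)I | intermediate
15 | cyclopropanol diol (free C1–OH) | OC1(CC1)[C@](C)(O[Si](CC)(CC)CC)C[C@H](O)/C=C(\C)CC[C@@H](C(C)(C)O[Si](CC)(CC)CC)C/C=C(/C)I | intermediate
16 | open-chain precursor: cyclopropanol, C13–OTES, C1–OTBDPS, C15–OTES, Z C9 iodide | OC1(CC1)[C@](C)(O[Si](CC)(CC)CC)C[C@H](O[Si](c1ccccc1)(c1ccccc1)C(C)(C)C)/C=C(\C)CC[C@@H](C(C)(C)O[Si](CC)(CC)CC)C/C=C(/C)I | intermediate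
17 | 14-membered C12 ketone | CC(C)(C)[Si](c1ccccc1)(c1ccccc1)O[C@@H]1/C=C(\C)CC[C@@H](C(C)(C)O[Si](CC)(CC)CC)C/C=C(/C)CCC(=O)[C@](C)(O[Si](CC)(CC)CC)C1 | intermediate
18 | (12R)-alcohol | CC(C)(C)[Si](c1ccccc1)(c1ccccc1)O[C@@H]1/C=C(\C)CC[C@@H](C(C)(C)O[Si](CC)(CC)CC)C/C=C(/C)CC[C@@H](O)[C@](C)(O[Si](CC)(CC)CC)C1 | intermediate
19 | (12R)-mesylate | CC(C)(C)[Si](c1ccccc1)(c1ccccc1)O[C@@H]1/C=C(\C)CC[C@@H](C(C)(C)O[Si](CC)(CC)CC)C/C=C(/C)CC[C@@H](OS(C)(=O)=O)[C@](C)(O[Si](CC)(CC)CC)C1 | intermediate
20 | dihydroxy mesylate (C13–OH and C15–OH free) | CC(C)(C)[Si](c1ccccc1)(c1ccccc1)O[C@@H]1/C=C(\C)CC[C@@H](C(C)(C)O)C/C=C(/C)CC[C@@H](OS(C)(=O)=O)[C@](C)(O)C1 | intermediate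
21 | (12S,13R)-epoxide, C15–OH free, C1–OTBDPS | CC(C)(C)[Si](c1ccccc1)(c1ccccc1)O[C@@H]1/C=C(\C)CC[C@@H](C(C)(C)O)C/C=C(/C)CC[C@@H]2O[C@]2(C)C1 | intermediate
22 | epoxy diol | O[C@@H]1/C=C(\C)CC[C@@H](C(C)(C)O)C/C=C(/C)CC[C@@H]2O[C@]2(C)C1 | intermediate
23 | CNP0282098.1 | CC(=O)O[C@@H]1/C=C(\C)CC[C@@H](C(C)(C)OC(C)=O)C/C=C(/C)CC[C@@H]2O[C@]2(C)C1 | target

Total step count: 17. Longest linear sequence: 17 steps, from (R)-α-terpineol 1.

**Three steps most likely to fail**

Step 12 (macrocyclisation).
- What may go wrong: intermolecular coupling may overtake ring closure. The C10 alkylpalladium may undergo β-hydride elimination before reductive elimination. Alkoxide binding at the crowded cyclopropanol may be so slow that base-induced ring opening takes over.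
- Fallback: the same C9–C10 bond is made by a B-alkyl Suzuki–Miyaura macrocyclisation, a known way to close large rings onto Z alkenyl iodides. It sets out from lactone 14, which is opened with MeNH(OMe)·HCl and AlMe3 in CH2Cl2 to the hydroxy Weinreb amide F1. This is silylated at once (TBDPSCl, imidazole) to the protected Weinreb amide F2. Vinylmagnesium bromide in THF at 0 °C, with inverse quench into cold aqueous acid, gives the vinyl ketone F3. Reduction with (S)-Me-CBS and catecholborane treats quaternary C13 as the large group and should give the (12R)-allylic alcohol F4. 9-BBN (2.2 equiv) hydroborates only the terminal alkene and caps the hydroxyl, giving the bis(9-BBN) adduct F5. F5 is added slowly to Pd(dppf)Cl2, AsPh3 and Cs2CO3 in DMF–THF–H2O, where the borinate is hydrolysed and the ring closes. The route is rejoined at alcohol 18.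

Step 10 (Kulinkovich reaction).
- What may go wrong: iodine–magnesium exchange or reduction of the alkenyl iodide by low-valent titanium, sluggish addition to the carbonyl beside quaternary C13, or migration of the C13 triethylsilyl group to the liberated C1 alkoxide.
- Fallback: the cyclopropanol is built by carbenoid cyclopropanation of an enol silane instead of from a titanacyclopropane. It sets out from lactone 14 and passes, by the two operations described above, through the protected Weinreb amide F2. MeMgBr converts F2 into the methyl ketone F6. Because C13 is quaternary, LiN(SiMe3)2 and TMSCl can enolise F6 only toward the methyl group, giving the enol silane F7. Et2Zn and CH2I2 (Simmons–Smith reaction, Furukawa variant; about one equivalent, CH2Cl2, 0 °C) attack this most electron-rich alkene first and give the silyloxycyclopropane F8. K2CO3 in MeOH removes the trimethylsilyl group, and the route is rejoined at precursor 16.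

Step 9 (CBS reduction at C1).
- What may go wrong: poor facial selectivity, because the C14 side with its neopentyl-type C13 may rival the alkenyl arm in size, and competing 1,4-reduction.
- Fallback: asymmetric catalysis is replaced by separation and stereoinversion. It sets out from ketone 12, which is reduced under Luche conditions (NaBH4, CeCl3·7H2O, MeOH, −78 °C) to 13 and its (1R)-hydroxy ester F9. Treatment with pyridinium p-toluenesulfonate gives lactone 14 and the (1R)-lactone F10, which are separated by chromatography. F10 is saponified (LiOH, THF–H2O) and carefully acidified in the cold to the (1R)-hydroxy acid F11. F11 is taken without storage into a Mitsunobu lactonisation (PPh3, diisopropyl azodicarboxylate, THF, 0 °C), where the carboxylate displaces the activated C1 oxygen with inversion. The route is rejoined at lactone 14.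

**Further compounds**
F1 | step 12 | hydroxy Weinreb amide (1S,13R) | CON(C)C(=O)[C@](C)(O[Si](CC)(CC)CC)C[C@H](O)/C=C(\C)CC[C@@H](C(C)(C)O[Si](CC)(CC)CC)C/C=C(/C)I
F2 | step 12 | protected Weinreb amide (C1–OTBDPS) | CON(C)C(=O)[C@](C)(O[Si](CC)(CC)CC)C[C@H](O[Si](c1ccccc1)(c1ccccc1)C(C)(C)C)/C=C(\C)CC[C@@H](C(C)(C)O[Si](CC)(CC)CC)C/C=C(/C)I
F3 | step 12 | vinyl ketone (C10=C11, C12 ketone) | C=CC(=O)[C@](C)(O[Si](CC)(CC)CC)C[C@H](O[Si](c1ccccc1)(c1ccccc1)C(C)(C)C)/C=C(\C)CC[C@@H](C(C)(C)O[Si](CC)(CC)CC)C/C=C(/C)I
F4 | step 12 | (12R)-allylic alcohol | C=C[C@@H](O)[C@](C)(O[Si](CC)(CC)CC)C[C@H](O[Si](c1ccccc1)(c1ccccc1)C(C)(C)C)/C=C(\C)CC[C@@H](C(C)(C)O[Si](CC)(CC)CC)C/C=C(/C)I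
F5 | step 12 | bis(9-BBN) adduct (C10 alkylborane, C12 borinate) | B1(C2CCCC1CCC2)CC[C@@H](OB1C2CCCC1CCC2)[C@](C)(O[Si](CC)(CC)CC)C[C@H](O[Si](c1ccccc1)(c1ccccc1)C(C)(C)C)/C=C(\C)CC[C@@H](C(C)(C)O[Si](CC)(CC)CC)C/C=C(/C)I
F6 | step 10 | methyl ketone at C12 | CC(=O)[C@](C)(O[Si](CC)(CC)CC)C[C@H](O[Si](c1ccccc1)(c1ccccc1)C(C)(C)C)/C=C(\C)CC[C@@H](C(C)(C)O[Si](CC)(CC)CC)C/C=C(/C)I
F7 | step 10 | enol silane of F6 | C=C(O[Si](C)(C)C)[C@](C)(O[Si](CC)(CC)CC)C[C@H](O[Si](c1ccccc1)(c1ccccc1)C(C)(C)C)/C=C(\C)CC[C@@H](C(C)(C)O[Si](CC)(CC)CC)C/C=C(/C)I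
F8 | step 10 | silyloxycyclopropane | C[Si](C)(C)OC1(CC1)[C@](C)(O[Si](CC)(CC)CC)C[C@H](O[Si](c1ccccc1)(c1ccccc1)C(C)(C)C)/C=C(\C)CC[C@@H](C(C)(C)O[Si](CC)(CC)CC)C/C=C(/C)I
F9 | step 9 | (1R)-hydroxy ester | COC(=O)[C@](C)(O[Si](CC)(CC)CC)C[C@@H](O)/C=C(\C)CC[C@@H](C(C)(C)O[Si](CC)(CC)CC)C/C=C(/C)I
F10 | step 9 | (1R)-lactone | O=C1O[C@H](C[C@@]1(C)O[Si](CC)(CC)CC)/C=C(\C)CC[C@@H](C(C)(C)O[Si](CC)(CC)CC)C/C=C(/C)I
F11 | step 9 | (1R)-hydroxy acid | OC(=O)[C@](C)(O[Si](CC)(CC)CC)C[C@@H](O)/C=C(\C)CC[C@@H](C(C)(C)O[Si](CC)(CC)CC)C/C=C(/C)I
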